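(The earlier runs and the new flask stem from a simulated flask on assumed constants, and the scatter is random.)

Over 3.0 d, Z turns into Q in these flasks, so the share of Z in Z plus Q tells how long ago Z was made.

| flask | G | D | remark | time |
|---|---|---|---|---|
| autumn | 0.050 M | 0.075 M | run made earlier |  |
| noon | 0.050 M | 0.11 M | run made earlier |  |
| eta | 0.050 M | 0.0750 M | everything together at the start | 3.0 d |
| beta | 0.050 M (fed, over 40 h) | 0.0750 M | all else is in the flask from the start; the feed brings no volume worth counting | 3.0 d |
| gamma | 0.050 M | 0.0750 M (fed, over 40 h) | all else is in the flask from the start; the feed brings no volume worth counting | 3.0 d |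

autumn run (percent of the G charged)

| time / d | Z / % | Q / % |
|---|---|---|
| 0.167 | 1.5 | 0.3 |
| 0.500 | 7.1 | 0.2 |
| 0.833 | 8.7 | 4.3 |
| 1.25 | 9.1 | 7.6 |
| 1.67 | 6.5 | 11.9 |
| 2.50 | 4.5 | 14.9 |
| 3.00 | 2.8 | 19.3 |

noon run (percent of the G charged)

| time / h | Z / % | Q / % |
|---|---|---|
| 0.500 | 0 | 0 |
| 0.833 | 0 | 0 |
| 1.33 | 0.6 | 1.4 |
| 2.00 | 0 | 0 |
| 3.00 | 0 | 0 |
| 5.00 | 5.4 | 0.1 |
| 8.00 | 8.8 | 1.3 |

(scatter of a reading: 1 percentage point)

- which flask leads in share of Z in Z plus Q ("all alike" within 1.5 percentage points) (eta / beta / gamma / all alike)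
- share of Z in Z plus Q at the end, eta
- share of Z in Z plus Q at the end, beta
- share of Z in Z plus Q at the end, gamma

- the numbers in the tables scatter by 1 percentage point (one standard deviation)
- steps thought possible: G + D -> E; D + E -> J; D + J -> Z; Z -> Q

In the autumn run, which has eta's charges, Q rose by 15 percentage points between 0.833 d and 3.00 d while the 5 Z readings there averaged 6.32%. That reads as a first-order loss of 1.10 d⁻¹, so the half-life of Z, the time in which Z loses half of itself to Q, reads as 0.633 d.

The final autumn share, 12.7%, then gives an age of 1.89 d, as if Z had been made at one moment. My own reckoning moves that moment later by the mid-feed time 0.833 d for gamma, since D enters 3 steps, and by a third of it for beta, since G enters one. Gamma comes to 31.3% and beta to 17.2%.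

The forecast names gamma: 14% for eta (11% to 17%), 22% for beta (16% to 27%) and 30% for gamma (23% to 37%), with “D stays lean, so Z forms late”. My beta lies below its figure.

The flasks give 12.2% for eta, 20.7% for beta and 30.0% for gamma, so gamma leads.

    G + D → E (k = 1.80 M⁻¹ h⁻¹)
    D + E → J (k = 1.80 M⁻¹ h⁻¹)
    D + J → Z (k = 1.70 M⁻¹ h⁻¹)
    Z → Q (k = 0.0440 h⁻¹)

In eta, the half-life of Z on its way to Q is 0.66 d, shorter than 3.0 d. With the half-life read from autumn, the final shares date Z, as if made at one moment, at an age of 1.92 d in eta, 1.44 d in beta and 1.10 d in gamma, the youngest.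

Gamma read at 12 d stands 14.2 half-lives past its asked time, which halves its share that many times, to about 0.00157% by this estimate. That flask gives a share of 0%, with Q at 21.5%.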